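## Structural features

The target 10 is a chroman. A benzene ring (C4a, C5–C8, C8a) is fused to a dihydropyran ring (O1, C2, C3, C4), with CHO on C5, OH on C6, H on C7 and CH3 on C8, so five of the six aromatic positions are substituted. C2 is the only stereocentre, an (R)-configured, fully substituted ether carbon bearing O1, CH3, the ring methylene C3 and C1′ of a (3′E,7′E)-4′,8′,12′-trimethyltrideca-3′,7′,11′-trienyl chain. Its two methylene arms (C3–C4–aryl and C1′–C2′–C3′=) differ only from the third atom on, and no functional group stands next to it, so C2 cannot be set by neighbouring-group control. The 1,5-triene does not tolerate strong Brønsted or Lewis acids (cation–olefin cyclisation), hydrogenation or electrophilic halogen, which rules out acid-mediated chroman closures and chromanone or chromene reductions; the p-alkoxyphenol is easily oxidised, and the salicylaldehyde reacts with amines and bases. In a finished 8-methylchroman-6-ol both positions ortho to the hydroxyl group (C5 and C7) are flanked by an sp3 carbon, so a late formylation has little to choose between them. The real difficulty is therefore threefold: the configuration at C2, a ring closure that respects the triene, and the placing of the formyl group on C5. The key step exploits three features: the formyl carbon on C5 stands ortho to C4a, the carbon that must be bonded to C4, and C4a–H is the only C–H ortho to it in a ring-opened precursor because C6 carries oxygen; C2 is quaternary, so a C3=C4 vinyl group on it has no allylic hydrogen and behaves like 3,3-dimethylbut-1-ene; and the C8 methyl group blocks the second position ortho to O1. With C4–C4a cut, the atoms C4–C3–C2(CH3)–C1′ and the rest of the chain are the intact C20 skeleton of an all-E allylic alcohol that can be bought.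

## Logic of the disconnections

**10 ⇒ 9.** No skeletal bond is cut; the O–H bond on the C6 oxygen is replaced by O–Si. The reason lies in the key step. A free hydroxyl group ortho to an imine would bind the metal as an anionic N,O-chelate and take the nitrogen away from C4a–H. The gain is tactical only. The forward step must free the phenol without acid, strong base or oxidant, and buffered fluoride meets this demand.

**9 ⇒ 8 ⇒ 7 (key disconnection).** The ring bond C4–C4a is cut, hydrogen returns to C4a, C3=C4 becomes a vinyl group on C2, and the C5 aldehyde is written as its N-benzylimine.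
- In one sentence, the route is the closure of the dihydropyran ring by imine-directed addition of C4a–H across the vinyl group of the acyclic tertiary allyl aryl ether 7.
- The cut is made here because the C5 substituent itself can select C4a–H. The formyl group is then on the ring from the start and needs no late regiochemical decision.
- The gain is large. A bicycle becomes a simple arene with an acyclic ether. Apart from its two auxiliary groups, 7 is an isomer of 10, and its O1–C2 bond has become allylic, which opens the next cut.
- The forward step has several demands. Insertion must occur into C4a–H only. Addition must be linear (C4, not C3, bonded to the ring). The temperature must stay below the onset of the aromatic Claisen rearrangement. The O1–C2 bond must not ionise, and the three trisubstituted olefins must be left alone.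

**7 ⇒ 6 ⇒ 5.** The C=N bond and the O–Si bond are cut. Both groups are auxiliaries of the key step (directing group, mask of the chelating OH), and both come off in the work-up of step 6 or in step 7. The gain is that 5 is the exact constitutional isomer of 10. The forward steps must be neutral or mildly basic, because the tertiary allylic ether is acid-labile.

**5 ⇒ 2 + 4.** The bond O1–C2 is cut.
- It is the only bond whose formation joins the whole C20 chain to the arene, creates the vinyl group for the key step, and sets C2, all in one operation.
- The gain is maximal. One fragment holds all three E-olefins ready-made, and the other holds all five arene substituents.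
- The forward step needs attack at the fully substituted allyl terminus (branched product), on one face, by one of the two hydroxyl groups of 4.

**2 ⇒ 1 and 4 ⇒ 3.** The C–O bond of the carbonate and the two O–CH3 bonds are cut. These are activations of commercial compounds. The carbonate supplies its own base on ionisation, and the substitution pattern of 3 already fixes CHO para to CH3. The only demand is that 4 be handled under inert gas.

## Other disconnections considered

**Alternative 1:** (the first that comes to mind) cut C5–CHO, then C2′–C3′.
- Forward route: the (S)-2-vinylchroman silyl ether A2 is hydroborated and coupled by B-alkyl Suzuki–Miyaura reaction with the (1E,5E)-alkenyl iodide A3, giving silyl ether A4. Desilylation gives (R)-δ-tocotrienol A1, and the key step is its ortho-formylation.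
- In A1, C5 and C7 are both ortho to the hydroxyl group and each is flanked by an sp3 carbon. The regiochemical decision therefore rests on a small electronic bias and falls on the last step, when the material is most valuable.
- A2 needs an asymmetric synthesis of its own, and A3 needs a stereodefined chain synthesis. The olefin geometry is thus built rather than bought, and the step count roughly doubles.
- In the chosen plan the formyl group is present from the start and does the work of choosing C4a.

**Alternative 2:** cut O1–C2 alone, in the biomimetic sense.
- Forward route: an enantioselective, proton-initiated 6-endo cyclisation of 2-methyl-6-geranylgeranylhydroquinone A5 to A1 with a chiral Brønsted acid, followed by formylation.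
- A5 has four trisubstituted olefins of nearly equal basicity. An acid strong enough to protonate the first one can also start cation–olefin cyclisation along the chain.
- The enantioface of an unfunctionalised olefin would have to be recognised without a binding handle.
- The C5/C7 problem of Alternative 1 remains. The chosen plan forms O1–C2 under neutral conditions at an allyl terminus that only one olefin can provide.

**Alternative 3:** cut O1–C2 and C3–C4 together.
- Forward route: an inverse-demand hetero-Diels–Alder reaction of the o-quinone methide A6 with the 1,1-disubstituted terminus of tetraene A7 (one methylenation away from a commercial C18 ketone), giving A4.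
- The cut is attractively convergent, with two bonds, the ring and the chain joined in one step.
- The configuration at C2 would depend on telling CH3 from CH2CH2R on an unactivated olefin that offers a catalyst nothing to hold.
- The electron-rich trisubstituted olefins of A7 compete for A6, and A6 dimerises readily. The formyl group again has to come last.
- The chosen plan splits the same ring into two steps, each with a clear controlling element (ligand pocket, directing group).

Key step: step 6

Assumption: in step 3 the (R,R)-ligand is taken, from the pocket model of the ligand, to give (R)-5 from the (E)-carbonate. Both antipodes of the ligand are commercial, so the (S,S)-ligand would be used with no other change if the configuration check on 5 requires it.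

## Steps

Step 1
Reactants: 1 (2E,6E,10E)-geranylgeraniol
Product: 2 (2E,6E,10E)-geranylgeranyl methyl carbonate
Conditions: ClCO2Me, pyridine, CH2Cl2, 0 °C to rt
Reagents that add atoms: methyl chloroformate, COC(=O)Cl
Why: O-acylation of a primary allylic alcohol under mildly basic conditions, which leaves the three E-olefins and the allylic position untouched. The methyl carbonate is chosen because its ionisation releases CO2 and methoxide, the only base needed in step 3.

Step 2
Reactants: 3 2,5-dimethoxy-4-methylbenzaldehyde
Product: 4 2,5-dihydroxy-4-methylbenzaldehyde
Conditions: BBr3 (3 equiv), CH2Cl2, −78 °C to rt; then H2O, under argon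
Reagents that add atoms: none
Why: Lewis-acid cleavage of aryl methyl ethers; the ether ortho to the formyl group falls first through chelation, and excess reagent takes the second. The aldehyde is only complexed and is released on hydrolysis.

Step 3
Reactants: 2 (2E,6E,10E)-geranylgeranyl methyl carbonate; 4 2,5-dihydroxy-4-methylbenzaldehyde
Product: 5 2-hydroxy-4-methyl-5-{[(3R,6E,10E)-3,7,11,15-tetramethylhexadeca-1,6,10,14-tetraen-3-yl]oxy}benzaldehyde
Conditions: Pd2(dba)3·CHCl3 (2.5 mol %), (R,R)-DACH-phenyl ligand [bis(2-diphenylphosphinobenzamide) of (1R,2R)-1,2-diaminocyclohexane] (7.5 mol %), CH2Cl2, 0 °C to rt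
Reagents that add atoms: none
Why: Tsuji–Trost asymmetric allylic alkylation with a phenol nucleophile: ionisation of 2 gives CO2, methoxide and a π-allylpalladium complex, and the phenoxide attacks the more substituted, more cationic terminus inside the chiral pocket to give the branched tertiary ether. C2 is set here: the two diastereomeric complexes interconvert by η3–η1–η3 at the unsubstituted terminus (future C4) faster than they are attacked, the syn/anti places of CH3 and chain inherited from the E-olefin are kept, and the ligand admits the phenoxide anti to Pd on one face only. Of the two hydroxyl groups of 4 only the one meta to the formyl group (future O1) should react, because the ortho one (future C6–OH) is tied up in a hydrogen bond to the formyl oxygen and its phenoxide is conjugatively deactivated.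

Step 4
Reactants: 5 2-hydroxy-4-methyl-5-{[(3R,6E,10E)-3,7,11,15-tetramethylhexadeca-1,6,10,14-tetraen-3-yl]oxy}benzaldehyde
Product: 6 4-methyl-5-{[(3R,6E,10E)-3,7,11,15-tetramethylhexadeca-1,6,10,14-tetraen-3-yl]oxy}-2-(triisopropylsilyloxy)benzaldehyde
Conditions: TIPSCl, imidazole, DMAP (cat.), DMF, rt
Reagents that add atoms: chlorotriisopropylsilane, CC(C)[Si](Cl)(C(C)C)C(C)C
Why: Standard silylation of a phenol under weakly basic conditions that do not endanger the acid-labile tertiary allylic ether. The bulky TIPS group is chosen because aryl silyl ethers ortho to a formyl group are otherwise labile towards amines.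

Step 5
Reactants: 6 4-methyl-5-{[(3R,6E,10E)-3,7,11,15-tetramethylhexadeca-1,6,10,14-tetraen-3-yl]oxy}-2-(triisopropylsilyloxy)benzaldehyde
Product: 7 (E)-N-benzylimine of 6
Conditions: BnNH2 (1.05 equiv), 4 Å MS, toluene, rt; filtered and concentrated, used crude
Reagents that add atoms: benzylamine, NCc1ccccc1
Why: Condensation of an aromatic aldehyde with a primary amine, driven by removal of water. In the favoured conformer the nitrogen lone pair points away from the C6 oxygen and towards C4a–H, as the key step requires.

Step 6
Reactants: 7 (E)-N-benzylimine of 6
Product: 9 (2R)-2,8-dimethyl-2-[(3E,7E)-4,8,12-trimethyltrideca-3,7,11-trienyl]-6-(triisopropylsilyloxy)chroman-5-carbaldehyde, via chroman N-benzylimine 8 (not isolated)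
Conditions: [RhCl(coe)2]2 (5 mol %), (dicyclohexylphosphino)ferrocene (15 mol %), toluene (0.05 M), 75 °C; then 1 N HCl, THF, rt
Reagents that add atoms: water, O
Why: The closest known reaction is the imine-directed C–H alkylation of the Murai type in its intramolecular Rh(I) form, the annulation of aromatic imines that carry an olefin on a meta heteroatom tether. The imine nitrogen binds Rh(I), which inserts into C4a–H, the only C–H ortho to the imine because C6 carries OTIPS, to give a five-membered aza-rhodacycle hydride. The vinyl group is held near C4a because the C8 methyl group turns the O1–C2 bond to that side and C2 is fully substituted (gem-disubstituent effect), so it coordinates and inserts into Rh–H. Hydride goes to C3 and Rh to the terminal C4, as with 3,3-dimethylbut-1-ene, because the alternative would place Rh on a secondary carbon next to the quaternary C2; C–C reductive elimination from the seven-membered rhodacycle then forms C4–C4a. The dihydropyran ring is thus closed in a formal 6-endo-trig mode (both olefin carbons end up in the ring) in preference to 5-exo closure to a five-membered ring. No stereocentre is formed: C2 is carried through unchanged because none of its four bonds is broken and the medium is neutral, and olefin migration is impossible because C2 bears no hydrogen. Chemoselectivity over the three trisubstituted olefins rests on their poor binding to Rh and their distance from C4a, and the electron-rich ferrocenyl dialkylphosphine allows a temperature meant to stay below the onset of the aromatic Claisen rearrangement of the tertiary allyl aryl ether. Dilute acid on work-up hydrolyses 8 to 9 and should leave the aryl TIPS ether and the triene intact.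

Step 7
Reactants: 9 (2R)-2,8-dimethyl-2-[(3E,7E)-4,8,12-trimethyltrideca-3,7,11-trienyl]-6-(triisopropylsilyloxy)chroman-5-carbaldehyde
Product: 10 (2R)-6-hydroxy-2,8-dimethyl-2-[(3E,7E)-4,8,12-trimethyltrideca-3,7,11-trienyl]chroman-5-carbaldehyde (target)
Conditions: TBAF (1.1 equiv), AcOH (1.1 equiv), THF, 0 °C, under argon
Reagents that add atoms: none
Why: Fluoride-mediated cleavage of an aryl silyl ether, made easier by the ortho-formyl group; acetic acid protonates the phenoxide at once, so the oxidation-prone anion does not persist. Triene, aldehyde and C2 are not affected.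

## Compound list

1 | (2E,6E,10E)-geranylgeraniol | CC(C)=CCC/C(C)=C/CC/C(C)=C/CC/C(C)=C/CO | starting material
2 | (2E,6E,10E)-geranylgeranyl methyl carbonate | CC(C)=CCC/C(C)=C/CC/C(C)=C/CC/C(C)=C/COC(=O)OC | intermediate
3 | 2,5-dimethoxy-4-methylbenzaldehyde | COc1cc(C=O)c(OC)cc1C | starting material
4 | 2,5-dihydroxy-4-methylbenzaldehyde | Oc1cc(C=O)c(O)cc1C | intermediate
5 | 2-hydroxy-4-methyl-5-{[(3R,6E,10E)-3,7,11,15-tetramethylhexadeca-1,6,10,14-tetraen-3-yl]oxy}benzaldehyde | CC(C)=CCC/C(C)=C/CC/C(C)=C/CC[C@](C)(C=C)Oc1cc(C=O)c(O)cc1C | intermediate
6 | 4-methyl-5-{[(3R,6E,10E)-3,7,11,15-tetramethylhexadeca-1,6,10,14-tetraen-3-yl]oxy}-2-(triisopropylsilyloxy)benzaldehyde | CC(C)=CCC/C(C)=C/CC/C(C)=C/CC[C@](C)(C=C)Oc1cc(C=O)c(O[Si](C(C)C)(C(C)C)C(C)C)cc1C | intermediate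
7 | (E)-N-benzylimine of 6 | CC(C)=CCC/C(C)=C/CC/C(C)=C/CC[C@](C)(C=C)Oc1cc(/C=N/Cc2ccccc2)c(O[Si](C(C)C)(C(C)C)C(C)C)cc1C | intermediate
8 | (E)-N-benzylimine of 9 (chroman N-benzylimine, not isolated) | CC(C)=CCC/C(C)=C/CC/C(C)=C/CC[C@]1(C)CCc2c(/C=N/Cc3ccccc3)c(O[Si](C(C)C)(C(C)C)C(C)C)cc(C)c2O1 | intermediate
9 | (2R)-2,8-dimethyl-2-[(3E,7E)-4,8,12-trimethyltrideca-3,7,11-trienyl]-6-(triisopropylsilyloxy)chroman-5-carbaldehyde | CC(C)=CCC/C(C)=C/CC/C(C)=C/CC[C@]1(C)CCc2c(C=O)c(O[Si](C(C)C)(C(C)C)C(C)C)cc(C)c2O1 | intermediate
10 | (2R)-6-hydroxy-2,8-dimethyl-2-[(3E,7E)-4,8,12-trimethyltrideca-3,7,11-trienyl]chroman-5-carbaldehyde (5-formyl-δ-tocotrienol, CNP0254563.2) | CC(C)=CCC/C(C)=C/CC/C(C)=C/CC[C@]1(C)CCc2c(C=O)c(O)cc(C)c2O1 | target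

## Step count and least certain steps

Total step count: 7. Longest linear sequence: 6 (steps 1, 3, 4, 5, 6, 7; equally 2, 3, 4, 5, 6, 7).

**Step 6 (key step).**
- The most likely failure is a thermal [3,3]-sigmatropic shift of the tertiary allyl aryl ether onto C4a competing with C–H insertion. This would erase C2. Such ethers rearrange at temperatures not far above the one planned.
- Second, hydrometalation in the branched sense could lead to 5-exo closure or to β-aryloxide elimination. Simple tethered olefins tend to prefer the smaller ring, and here only the quaternary C2 argues against it.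
- Third, Rh(I) could ionise the allylic O1–C2 bond.
- Fallback (sets out from 6, returns at 9): the C4–C4a bond is made by cross-coupling instead of C–H activation. Aldehyde 6 is masked in situ as its α-amino alkoxide with lithium N,N,N′-trimethylethylenediamide. It is lithiated with n-BuLi at C4a, the only position ortho to the masked formyl group and also ortho to O1, and quenched with iodine at −78 °C to give the C4a-iodo aldehyde F1. Aprotic acetalisation (1,2-bis(trimethylsilyloxy)ethane, cat. TMSOTf, CH2Cl2, −78 °C) gives the iodo dioxolane F2. 9-BBN adds only to the monosubstituted olefin to give the primary B-alkyl-9-BBN derivative F3. This is closed in the same flask by intramolecular B-alkyl Suzuki–Miyaura coupling (PdCl2(dppf), K3PO4, THF/DMF/H2O, rt to 50 °C) to the chroman dioxolane F4. PPTS in wet acetone then returns 9.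

**Step 3.**
- The most likely failure is insufficient facial selectivity together with leakage to the linear ether. The nucleophile carries an ortho-methyl group and the electrophilic terminus is fully substituted. Re-ionisation of the product by Pd(0) would erode both selectivities with time.
- Fallback (sets out from 1, returns at 9): C2 is set by reagent-controlled epoxidation, and the order of the two ring bonds is reversed.
- Sharpless epoxidation of 1 (D-(−)-diethyl tartrate, Ti(OiPr)4, t-BuOOH, 4 Å MS, CH2Cl2, −20 °C) gives (2R,3R)-2,3-epoxygeranylgeraniol F5. I2/PPh3/imidazole gives the epoxy iodide F6. Zinc dust in ethanol opens it reductively to (R)-geranyllinalool F7 without touching the C–O bond at the tertiary centre.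
- Commercial 5-bromo-2-hydroxy-4-methylbenzaldehyde F8 is silylated to its TIPS ether F9 and condensed with benzylamine to the N-benzylimine F10.
- Intermolecular imine-directed ortho-alkylation of F10 with the vinyl group of F7 (Rh(I)/phosphine, toluene) gives the alkylated imine F11, which is hydrolysed on work-up to the bromo aldehyde tertiary alcohol F12.
- An intramolecular Buchwald–Hartwig-type etherification (Pd(OAc)2, di-tert-butylphosphinobiaryl ligand, Cs2CO3, toluene) forms O1–C8a with retention at C2 and gives 9.

**Step 2.**
- The likely failures are aerial oxidation of the electron-rich formylhydroquinone during aqueous work-up, incomplete cleavage of the non-chelated ether and, downstream, loss of site selectivity between the two hydroxyl groups in step 3.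
- Fallback (sets out from 2, returns at 5): 4 is avoided, and the formyl group is introduced after the etherification. Commercial methylhydroquinone F13 is silylated at its less hindered hydroxyl group (TBSCl, imidazole, DMF) to 4-(tert-butyldimethylsilyloxy)-2-methylphenol F14, which offers a single free OH. The allylic alkylation of step 3 with 2 gives the tertiary aryl ether F15, and TBAF gives the phenol F16.
- Magnesium-mediated ortho-formylation (MgCl2, Et3N, paraformaldehyde, THF, reflux; Casnati–Skattebøl) should then go to C5 and give 5. In the open-chain ether C5 has a hydrogen neighbour (C4a–H), whereas C7 is wedged between the hydroxyl group and the C8 methyl group.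

## Further compounds

F1 | step 6 | 6-iodo derivative of 6 (iodine on the future C4a) | CC(C)=CCC/C(C)=C/CC/C(C)=C/CC[C@](C)(C=C)Oc1c(I)c(C=O)c(O[Si](C(C)C)(C(C)C)C(C)C)cc1C
F2 | step 6 | 1,3-dioxolane of F1 | CC(C)=CCC/C(C)=C/CC/C(C)=C/CC[C@](C)(C=C)Oc1c(I)c(C2OCCO2)c(O[Si](C(C)C)(C(C)C)C(C)C)cc1C
F3 | step 6 | primary B-alkyl-9-BBN derivative of F2 (boron on the future C4, ether carbon configured as in 6) | CC(C)=CCC/C(C)=C/CC/C(C)=C/CC[C@](C)(CCB1C2CCCC1CCC2)Oc1c(I)c(C2OCCO2)c(O[Si](C(C)C)(C(C)C)C(C)C)cc1C
F4 | step 6 | 1,3-dioxolane of 9 | CC(C)=CCC/C(C)=C/CC/C(C)=C/CC[C@]1(C)CCc2c(C3OCCO3)c(O[Si](C(C)C)(C(C)C)C(C)C)cc(C)c2O1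
F5 | step 3 | (2R,3R)-2,3-epoxygeranylgeraniol | CC(C)=CCC/C(C)=C/CC/C(C)=C/CC[C@@]1(C)O[C@@H]1CO
F6 | step 3 | epoxy iodide derived from F5 (CH2I in place of CH2OH) | CC(C)=CCC/C(C)=C/CC/C(C)=C/CC[C@@]1(C)O[C@@H]1CI
F7 | step 3 | (R)-geranyllinalool, (3R,6E,10E)-3,7,11,15-tetramethylhexadeca-1,6,10,14-tetraen-3-ol | CC(C)=CCC/C(C)=C/CC/C(C)=C/CC[C@](C)(C=C)O
F8 | step 3 | 5-bromo-2-hydroxy-4-methylbenzaldehyde | Cc1cc(O)c(C=O)cc1Br
F9 | step 3 | 5-bromo-4-methyl-2-(triisopropylsilyloxy)benzaldehyde | Cc1cc(O[Si](C(C)C)(C(C)C)C(C)C)c(C=O)cc1Br
F10 | step 3 | (E)-N-benzylimine of F9 | Cc1cc(O[Si](C(C)C)(C(C)C)C(C)C)c(/C=N/Cc2ccccc2)cc1Br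
F11 | step 3 | (E)-N-benzylimine of F12 | CC(C)=CCC/C(C)=C/CC/C(C)=C/CC[C@@](C)(O)CCc1c(Br)c(C)cc(O[Si](C(C)C)(C(C)C)C(C)C)c1/C=N/Cc1ccccc1
F12 | step 3 | 3-bromo-2-[(3R,6E,10E)-3-hydroxy-3,7,11,15-tetramethylhexadeca-6,10,14-trienyl]-4-methyl-6-(triisopropylsilyloxy)benzaldehyde | CC(C)=CCC/C(C)=C/CC/C(C)=C/CC[C@@](C)(O)CCc1c(Br)c(C)cc(O[Si](C(C)C)(C(C)C)C(C)C)c1C=O
F13 | step 2 | methylhydroquinone | Cc1cc(O)ccc1O
F14 | step 2 | 4-(tert-butyldimethylsilyloxy)-2-methylphenol | Cc1cc(O[Si](C)(C)C(C)(C)C)ccc1O
F15 | step 2 | tert-butyldimethylsilyl ether of F16 | CC(C)=CCC/C(C)=C/CC/C(C)=C/CC[C@](C)(C=C)Oc1ccc(O[Si](C)(C)C(C)(C)C)cc1C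
F16 | step 2 | 3-methyl-4-{[(3R,6E,10E)-3,7,11,15-tetramethylhexadeca-1,6,10,14-tetraen-3-yl]oxy}phenol | CC(C)=CCC/C(C)=C/CC/C(C)=C/CC[C@](C)(C=C)Oc1ccc(O)cc1C
A1 | alternative 1 | (R)-δ-tocotrienol | CC(C)=CCC/C(C)=C/CC/C(C)=C/CC[C@]1(C)CCc2cc(O)cc(C)c2O1
A2 | alternative 1 | (S)-6-(tert-butyldimethylsilyloxy)-2,8-dimethyl-2-vinylchroman | C=C[C@]1(C)CCc2cc(O[Si](C)(C)C(C)(C)C)cc(C)c2O1
A3 | alternative 1 | (1E,5E)-1-iodo-2,6,10-trimethylundeca-1,5,9-triene | CC(C)=CCC/C(C)=C/CC/C(C)=C/I
A4 | alternative 1 | tert-butyldimethylsilyl ether of A1 | CC(C)=CCC/C(C)=C/CC/C(C)=C/CC[C@]1(C)CCc2cc(O[Si](C)(C)C(C)(C)C)cc(C)c2O1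
A5 | alternative 2 | 2-methyl-6-[(2E,6E,10E)-geranylgeranyl]hydroquinone | CC(C)=CCC/C(C)=C/CC/C(C)=C/CC/C(C)=C/Cc1cc(O)cc(C)c1O
A6 | alternative 3 | 4-(tert-butyldimethylsilyloxy)-2-methyl-6-methylenecyclohexa-2,4-dienone (o-quinone methide) | C=C1C=C(O[Si](C)(C)C(C)(C)C)C=C(C)C1=O
A7 | alternative 3 | (5E,9E)-2,6,10,14-tetramethylpentadeca-1,5,9,13-tetraene | CC(C)=CCC/C(C)=C/CC/C(C)=C/CCC(C)=C
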